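**Strategy.** Ring C of unit 1 (the eriodictyol-type flavanone) is disconnected across C4–C4a and C2–C3. This splits the target into an O-aryl oxocarbenium ion (ring A, O1, C2, ring B) and a two-carbon ketene equivalent (C3–C4) carried on C8'' of enantiopure taxifolin (unit 2). The key step is a cationic [4+2] annulation: an aryloxy(aryl)methyl pivalate is ionised, an 8-ethoxyethynyl taxifolin ether adds through C3 to C2, and the resulting ketenium carbon C4 acylates ring A at C4a; hydrolysis gives the C4 ketone. It exploits the nucleophilic ortho carbon C4a of phloroglucinol ring A and the aldehyde oxidation level of C2. C2 forms as both epimers; enantiopure unit 2 makes them separable diastereomers.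

Key step: step 5

Remark: locants without primes refer to unit 1 (rings A, C, B); double-primed locants refer to unit 2 (the taxifolin unit) in the biflavanone. Compounds 5 to 10 carry plain chromanone locants, and their C8 becomes C8'' of the target. (+)-Taxifolin, 3,5-bis(benzyloxy)phenol, 3,4-bis(benzyloxy)benzaldehyde and ethoxyacetylene are taken as commercial. Acetal 4 is used as the racemate, because its acetal stereocentre is destroyed on ionisation in step 5.

Step 1
Reactants: 1 3,4-bis(benzyloxy)benzaldehyde; 2 3,5-bis(benzyloxy)phenol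
Product: 4 [3,4-bis(benzyloxy)phenyl][3,5-bis(benzyloxy)phenoxy]methyl pivalate (racemic), via chloro[3,4-bis(benzyloxy)phenyl]methyl pivalate 3 (not isolated)
Conditions: PivCl (1.05 equiv), ZnCl2 (5 mol %), CH2Cl2, 0 °C to rt, volatiles removed in vacuo; then 2 (1.0 equiv), Cs2CO3, MeCN, 0 °C; Et3N-deactivated silica
Reagents that add atoms: pivaloyl chloride, CC(C)(C)C(=O)Cl
Why: ZnCl2-catalysed addition of the acyl chloride across the aldehyde C=O gives the α-chlorobenzyl ester 3, whose chloride is displaced by one equivalent of the cesium phenoxide in an SN1-like Williamson O-alkylation through the p-alkoxy-stabilised acyloxycarbenium ion, the hindered pivaloyl carbonyl resisting acyl transfer; the acetal carbon forms as a racemate.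

Step 2
Reactants: 5 (+)-taxifolin, (2R,3R)-2-(3,4-dihydroxyphenyl)-3,5,7-trihydroxychroman-4-one
Product: 6 (2R,3R)-5,7-bis(benzyloxy)-2-[3,4-bis(benzyloxy)phenyl]-3-hydroxychroman-4-one
Conditions: BnBr (4.5 equiv), K2CO3, DMF, rt, argon
Reagents that add atoms: benzyl bromide, BrCc1ccccc1
Why: Williamson O-benzylation of the four phenols (the chelated 5-OH last) with carbonate, which is too weak to alkylate the secondary 3-OH and at room temperature should not open the pyranone ring by retro-oxa-Michael reaction, so C2 and C3 keep the (2R,3R) configuration of the chiral pool.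

Step 3
Reactants: 6 (2R,3R)-5,7-bis(benzyloxy)-2-[3,4-bis(benzyloxy)phenyl]-3-hydroxychroman-4-one
Product: 7 (2R,3R)-5,7-bis(benzyloxy)-2-[3,4-bis(benzyloxy)phenyl]-3-hydroxy-8-iodochroman-4-one
Conditions: NIS (1.05 equiv), CF3CO2H (cat.), MeCN/CH2Cl2, 0 °C to rt, dark
Reagents that add atoms: N-iodosuccinimide, O=C1CCC(=O)N1I
Why: Electrophilic aromatic iodination of the most electron-rich ring (three oxygen donors) at C8, which is flanked by the ring oxygen and 7-OBn and in 5-O-alkylated 5,7-dioxygenated flavonoids is favoured over the more hindered C6 between two benzyloxy groups; the stereocentres are not involved.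

Step 4
Reactants: 7 (2R,3R)-5,7-bis(benzyloxy)-2-[3,4-bis(benzyloxy)phenyl]-3-hydroxy-8-iodochroman-4-one; 8 ethoxyacetylene
Product: 9 (2R,3R)-5,7-bis(benzyloxy)-2-[3,4-bis(benzyloxy)phenyl]-8-(ethoxyethynyl)-3-hydroxychroman-4-one
Conditions: 8 (3 equiv), n-BuLi, THF, −78 °C; ZnCl2, −78 to 0 °C; then 7, Pd(PPh3)4 (5 mol %), THF, rt to 40 °C; NaHCO3 work-up, Et3N-deactivated silica
Reagents that add atoms: none
Why: Negishi cross-coupling of ethoxyethynylzinc chloride (from lithiated ethoxyacetylene and ZnCl2) with the aryl iodide under zerovalent palladium catalysis, the weakly basic zinc acetylide leaving the enolisable flavanonol intact while the excess reagent covers the free 3-OH and buffered isolation protects the acid-labile ynol ether.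

Step 5
Reactants: 4 [3,4-bis(benzyloxy)phenyl][3,5-bis(benzyloxy)phenoxy]methyl pivalate (racemic); 9 (2R,3R)-5,7-bis(benzyloxy)-2-[3,4-bis(benzyloxy)phenyl]-8-(ethoxyethynyl)-3-hydroxychroman-4-one
Product: 12 (2S,3R)-5,7-bis(benzyloxy)-2-[3,4-bis(benzyloxy)phenyl]-3-{(2R,3R)-5,7-bis(benzyloxy)-2-[3,4-bis(benzyloxy)phenyl]-3-hydroxy-4-oxochroman-8-yl}chroman-4-one, via 3-O-trimethylsilyl ynol ether 10 (not isolated), via 4-ethoxy-2H-chromene enol ether 11 (not isolated)
Conditions: 4 (1.3 equiv), Me3SiOTf (2.3 equiv), 2,6-di-tert-butyl-4-methylpyridine (2.5 equiv), 4 Å MS, CH2Cl2, −78 to −40 °C; then 2 M HCl, THF, rt; chromatography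
Reagents that add atoms: water, O
Why: Proposed new method: Me3SiOTf silylates the 3-OH of 9 (giving 10) and the pivalate carbonyl of 4, which leaves as trimethylsilyl pivalate to give the O-aryl oxocarbenium ion ArO+=CH–Ar, a cationic 2-oxadiene (C4a=C8a–O1=C2); the aryl-bearing alkyne carbon (future C3) attacks C2, the ethoxy-stabilised ketenium carbon (future C4) is captured by the ortho carbon C4a of the 3,5-bis(benzyloxy)phenoxy ring, the hindered pyridine removes the Wheland proton to give enol ether 11, and aqueous acid hydrolyses the enol ether to the C4 ketone and cleaves the silyl ether. The closest known reaction types are the oxa-Povarov reaction (Lewis-acid-generated O-aryl oxocarbenium ions with alkenes giving chromans) and the Friedel–Crafts capture of ketenium ions from ynol-type alkynes giving cyclic aryl ketones; an ynol ether as the two-carbon partner of such an oxocarbenium ion has not been shown. Ring C of unit 1 closes as a formal [4+2] annulation in two events: intermolecular C2–C3 bond formation, then a six-membered Friedel–Crafts closure of C4a onto the sp-hybridised ketenium carbon (6-exo with respect to the C4=O+ bond, C3=C4 staying in the ring). C3 is set under thermodynamic control in the acidic hydrolysis, where the enolisable benzylic α-keto centre should settle trans (diequatorial) to the C2 aryl group; C2 is formed without reagent control (only weak 1,5-induction from C2'' can be expected), so both trans diastereomers should form and the (2S,3R) isomer 12 is separated by chromatography from its (2R,3S) diastereomer, which is possible because unit 2 is enantiopure. Regioselectivity rests on the substrate alone, since pivalate is the only group of 4 that Me3SiOTf can remove and its silyl ester is no competing nucleophile, the two ortho carbons of the symmetric phenoxy ring are equivalent and the ethoxy group makes only the aryl-bearing alkyne carbon nucleophilic, while the high π-nucleophilicity of the ynol ether should let it outrun Friedel–Crafts alkylation of the bystander arenes.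

Step 6
Reactants: 12 (2S,3R)-5,7-bis(benzyloxy)-2-[3,4-bis(benzyloxy)phenyl]-3-{(2R,3R)-5,7-bis(benzyloxy)-2-[3,4-bis(benzyloxy)phenyl]-3-hydroxy-4-oxochroman-8-yl}chroman-4-one
Product: 13 (2S,3R)-2-(3,4-dihydroxyphenyl)-3-[(2R,3R)-2-(3,4-dihydroxyphenyl)-3,5,7-trihydroxy-4-oxochroman-8-yl]-5,7-dihydroxychroman-4-one
Conditions: H2 (1 atm), Pd(OH)2/C, THF/MeOH, rt, stopped at the calculated uptake
Reagents that add atoms: none
Why: Heterogeneous hydrogenolysis of the eight benzyl aryl ethers under neutral conditions should leave the two aryl ketones, the benzylic C2–O1 and C2''–O1'' bonds and all four stereocentres untouched.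

**Compound list**

1 | 3,4-bis(benzyloxy)benzaldehyde | O=Cc1ccc(OCc2ccccc2)c(OCc2ccccc2)c1 | starting material
2 | 3,5-bis(benzyloxy)phenol | Oc1cc(OCc2ccccc2)cc(OCc2ccccc2)c1 | starting material
3 | chloro[3,4-bis(benzyloxy)phenyl]methyl pivalate (racemic) | CC(C)(C)C(=O)OC(Cl)c1ccc(OCc2ccccc2)c(OCc2ccccc2)c1 | intermediate
4 | [3,4-bis(benzyloxy)phenyl][3,5-bis(benzyloxy)phenoxy]methyl pivalate (racemic) | CC(C)(C)C(=O)OC(Oc1cc(OCc2ccccc2)cc(OCc2ccccc2)c1)c1ccc(OCc2ccccc2)c(OCc2ccccc2)c1 | intermediate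
5 | (+)-taxifolin, (2R,3R)-2-(3,4-dihydroxyphenyl)-3,5,7-trihydroxychroman-4-one | Oc1cc(O)c2c(c1)O[C@H](c1ccc(O)c(O)c1)[C@@H](O)C2=O | starting material
6 | (2R,3R)-5,7-bis(benzyloxy)-2-[3,4-bis(benzyloxy)phenyl]-3-hydroxychroman-4-one | O(Cc1ccccc1)c1cc(OCc3ccccc3)c2c(c1)O[C@H](c1ccc(OCc3ccccc3)c(OCc3ccccc3)c1)[C@@H](O)C2=O | intermediate
7 | (2R,3R)-5,7-bis(benzyloxy)-2-[3,4-bis(benzyloxy)phenyl]-3-hydroxy-8-iodochroman-4-one | O(Cc1ccccc1)c1cc(OCc3ccccc3)c2c(c1I)O[C@H](c1ccc(OCc3ccccc3)c(OCc3ccccc3)c1)[C@@H](O)C2=O | intermediate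
8 | ethoxyacetylene (ethoxyethyne) | C#COCC | starting material
9 | (2R,3R)-5,7-bis(benzyloxy)-2-[3,4-bis(benzyloxy)phenyl]-8-(ethoxyethynyl)-3-hydroxychroman-4-one | O(Cc1ccccc1)c1cc(OCc3ccccc3)c2c(c1C#COCC)O[C@H](c1ccc(OCc3ccccc3)c(OCc3ccccc3)c1)[C@@H](O)C2=O | intermediate
10 | (2R,3R)-5,7-bis(benzyloxy)-2-[3,4-bis(benzyloxy)phenyl]-8-(ethoxyethynyl)-3-(trimethylsilyloxy)chroman-4-one | O(Cc1ccccc1)c1cc(OCc3ccccc3)c2c(c1C#COCC)O[C@H](c1ccc(OCc3ccccc3)c(OCc3ccccc3)c1)[C@@H](O[Si](C)(C)C)C2=O | intermediate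
11 | (2R,3R)-5,7-bis(benzyloxy)-2-[3,4-bis(benzyloxy)phenyl]-8-{(2R)-5,7-bis(benzyloxy)-2-[3,4-bis(benzyloxy)phenyl]-4-ethoxy-2H-chromen-3-yl}-3-(trimethylsilyloxy)chroman-4-one (chromene C2 has the spatial arrangement of C2 in 12; its descriptor is R because the CIP priorities change) | CCOC1=C(c3c(OCc5ccccc5)cc(OCc5ccccc5)c4c3O[C@H](c3ccc(OCc5ccccc5)c(OCc5ccccc5)c3)[C@@H](O[Si](C)(C)C)C4=O)[C@@H](c3ccc(OCc5ccccc5)c(OCc5ccccc5)c3)Oc2cc(OCc5ccccc5)cc(OCc5ccccc5)c12 | intermediate
12 | (2S,3R)-5,7-bis(benzyloxy)-2-[3,4-bis(benzyloxy)phenyl]-3-{(2R,3R)-5,7-bis(benzyloxy)-2-[3,4-bis(benzyloxy)phenyl]-3-hydroxy-4-oxochroman-8-yl}chroman-4-one | O=C1c2c(OCc3ccccc3)cc(OCc3ccccc3)cc2O[C@H](c2ccc(OCc3ccccc3)c(OCc3ccccc3)c2)[C@H]1c1c(OCc3ccccc3)cc(OCc3ccccc3)c2c1O[C@H](c1ccc(OCc3ccccc3)c(OCc3ccccc3)c1)[C@@H](O)C2=O | intermediate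
13 | (2S,3R)-2-(3,4-dihydroxyphenyl)-3-[(2R,3R)-2-(3,4-dihydroxyphenyl)-3,5,7-trihydroxy-4-oxochroman-8-yl]-5,7-dihydroxychroman-4-one (EANPDB:THYM_00006) | O=C1c2c(O)cc(O)cc2O[C@H](c2ccc(O)c(O)c2)[C@H]1c1c(O)cc(O)c2c1O[C@H](c1ccc(O)c(O)c1)[C@@H](O)C2=O | target

**Step count.** Total: 6 steps. Longest linear sequence: 5 steps (5 → 6 → 7 → 9 → 12 → 13).

**Steps most likely to fail**

1. Step 5 (proposed new method). Several processes may go wrong:
   - the ketenium ion may be intercepted by a neighbouring ether oxygen instead of closing on C4a (5-endo attack of the 7''-benzyloxy oxygen with loss of benzyl, or four-membered closure with the aryloxy oxygen);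
   - the ynol ether may be protonated or hydrated;
   - the oxocarbenium ion may alkylate bystander electron-rich rings;
   - the missing facial selectivity at C2 makes the diastereomer separation necessary.

   Fallback with known chemistry, setting out from 9 (with 2 and 1) and returning at 12: heating 9 with an excess of phenol 2 in toluene at about 120 °C should release ethylene by retro-ene fragmentation of the ethoxyalkyne; the aryl ketene so formed is trapped by the phenol as 3,5-bis(benzyloxy)phenyl 2-[(2R,3R)-5,7-bis(benzyloxy)-2-(3,4-bis(benzyloxy)phenyl)-3-hydroxy-4-oxochroman-8-yl]acetate F1. Fries rearrangement of this ester (Sc(OTf)3, toluene, 80 °C, or photochemically) should give the 2-hydroxydeoxybenzoin 1-[2,4-bis(benzyloxy)-6-hydroxyphenyl]-2-[(2R,3R)-5,7-bis(benzyloxy)-2-(3,4-bis(benzyloxy)phenyl)-3-hydroxy-4-oxochroman-8-yl]ethan-1-one F2, which already holds the C4–C4a bond. Cyclocondensation of the deoxybenzoin with aldehyde 1 (piperidine, EtOH, reflux; Knoevenagel condensation then oxa-Michael closure, the standard entry to 2,3-trans-2,3-diarylchroman-4-ones) returns to 12 after the same separation of diastereomers.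

2. Step 4. Oxidative addition at the doubly ortho-substituted iodide may be slow, and the acid-labile ynol ether may hydrate to the ethyl arylacetate during work-up or chromatography.

   Fallback, setting out from 7 and returning at 12: Negishi–Reformatsky arylation of 7 with BrZnCH2CO2t-Bu (Pd(dba)2, P(t-Bu)3, THF, rt) should give tert-butyl 2-[(2R,3R)-5,7-bis(benzyloxy)-2-(3,4-bis(benzyloxy)phenyl)-3-hydroxy-4-oxochroman-8-yl]acetate F3. Acidolysis (CF3CO2H, CH2Cl2, 0 °C) gives 2-[(2R,3R)-5,7-bis(benzyloxy)-2-(3,4-bis(benzyloxy)phenyl)-3-hydroxy-4-oxochroman-8-yl]acetic acid F4. Esterification with phenol 2 (EDC·HCl, DMAP, CH2Cl2) gives the aryl ester F1, which is carried through the Fries rearrangement and the aldehyde cyclocondensation described above to 12.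

3. Step 1. The acyl chloride–aldehyde addition may stop at an unfavourable equilibrium for this electron-rich aldehyde, the phenoxide may attack the pivaloyl carbonyl (acyl transfer) instead of the benzylic carbon, and the acid-labile mixed acetal may hydrolyse on isolation.

   Fallback, setting out from 1 and returning at 12: deoxychlorination of aldehyde 1 (SOCl2, DMF cat., CH2Cl2, 0 °C to rt) should give 1,2-bis(benzyloxy)-4-(dichloromethyl)benzene F5. Double Williamson displacement of its two chlorides with two equivalents of the sodium salt of phenol 2 (NaH, THF/DMF, 0 °C to rt) gives the symmetric diaryl acetal 3,4-bis(benzyloxy)benzaldehyde bis[3,5-bis(benzyloxy)phenyl] acetal F6. This acetal takes the place of 4 in step 5, where loss of either aryloxy group under Me3SiOTf gives the same O-aryl oxocarbenium ion, and the route is rejoined at 12.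

**Further compounds**

F1 | step 5 | 3,5-bis(benzyloxy)phenyl 2-[(2R,3R)-5,7-bis(benzyloxy)-2-(3,4-bis(benzyloxy)phenyl)-3-hydroxy-4-oxochroman-8-yl]acetate | O=C(Cc1c(OCc3ccccc3)cc(OCc3ccccc3)c2c1O[C@H](c1ccc(OCc3ccccc3)c(OCc3ccccc3)c1)[C@@H](O)C2=O)Oc1cc(OCc3ccccc3)cc(OCc3ccccc3)c1
F2 | step 5 | 1-[2,4-bis(benzyloxy)-6-hydroxyphenyl]-2-[(2R,3R)-5,7-bis(benzyloxy)-2-(3,4-bis(benzyloxy)phenyl)-3-hydroxy-4-oxochroman-8-yl]ethan-1-one | O=C(Cc1c(OCc3ccccc3)cc(OCc3ccccc3)c2c1O[C@H](c1ccc(OCc3ccccc3)c(OCc3ccccc3)c1)[C@@H](O)C2=O)c1c(O)cc(OCc3ccccc3)cc1OCc1ccccc1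
F3 | step 4 | tert-butyl 2-[(2R,3R)-5,7-bis(benzyloxy)-2-(3,4-bis(benzyloxy)phenyl)-3-hydroxy-4-oxochroman-8-yl]acetate | CC(C)(C)OC(=O)Cc1c(OCc3ccccc3)cc(OCc3ccccc3)c2c1O[C@H](c1ccc(OCc3ccccc3)c(OCc3ccccc3)c1)[C@@H](O)C2=O
F4 | step 4 | 2-[(2R,3R)-5,7-bis(benzyloxy)-2-(3,4-bis(benzyloxy)phenyl)-3-hydroxy-4-oxochroman-8-yl]acetic acid | OC(=O)Cc1c(OCc3ccccc3)cc(OCc3ccccc3)c2c1O[C@H](c1ccc(OCc3ccccc3)c(OCc3ccccc3)c1)[C@@H](O)C2=O
F5 | step 1 | 1,2-bis(benzyloxy)-4-(dichloromethyl)benzene | ClC(Cl)c1ccc(OCc2ccccc2)c(OCc2ccccc2)c1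
F6 | step 1 | 3,4-bis(benzyloxy)benzaldehyde bis[3,5-bis(benzyloxy)phenyl] acetal | C(Oc1cc(OCc2ccccc2)cc(OCc2ccccc2)c1)(Oc1cc(OCc2ccccc2)cc(OCc2ccccc2)c1)c1ccc(OCc2ccccc2)c(OCc2ccccc2)c1
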